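Late in a run the two earlier flasks have levelled off, and far apart: maple stands at 0% target after 120 s, while elm's last readings average 44.0%, a roof of 0.484 M read from them.

| flask | substrate | reagent | initiator | remark | time |
|---|---|---|---|---|---|
| maple | 0.11 M | 0.56 M | 8 mM | run made earlier |  |
| elm | 1.1 M | 0.56 M | 8 mM | run made earlier |  |
| Wednesday's | 0.20 M | 0.560 M | 8.0 mM |  | 3.0 min |
| Saturday's | 0.40 M | 0.560 M | 8.0 mM |  | 3.0 min |
| Monday's | 0.80 M | 0.560 M | 8.0 mM |  | 3.0 min |
| Tuesday's | 1.5 M | 0.560 M | 8.0 mM |  | 3.0 min |

| run | time / s | target / % |
|---|---|---|
| maple | 15.0 | 46 |
| maple | 40.0 | 14 |
| maple | 80.0 | 0 |
| maple | 120 | 0 |
| elm | 15.0 | 40 |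
| elm | 40.0 | 45 |
| elm | 80.0 | 42 |
| elm | 120 | 45 |

(standard deviation of a reading: 2 percentage points)

- in percentages every species weighs as the substrate in it: one ended chains counts as two
- steps thought possible: initiator -> 2 initiating radical; substrate + initiating radical -> chain carrier; reagent + chain carrier -> target + initiating radical; 2 chain carrier -> ended chains; reagent + target -> over-reaction product
- a step back or a flat step of under half a percent of the largest counts as no turn
- "hardly changes" means that all values lie within two and a half points (for a concentration: within two and a half percent of the largest)
- a step back or a flat step of under half a percent of the largest counts as no turn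

1. [target] at the end for Wednesday's, Saturday's, Monday's, Tuesday's, in this order
2. the course of these numbers from the first flask to the last (rises all the way / falls all the way / hardly changes / falls, then rises / rises, then falls)

Two chemists dispute this row. The first holds that one reagent makes one target and that the target then stays, so a flask gives its substrate charge up to elm's roof: 0.20 M, 0.40 M, then 0.484 M twice. He takes maple's fall for a feature of a charge as small as 0.11 M.

The second points out that reagent also attacks the target, so a substrate carried through to over-reaction product costs two reagent. Her zero of the scale is the break-even charge, 0.280 M, half of c(reagent): the substrate charge whose full passage to over-reaction product takes exactly the reagent charged. Below it, reagent stands over by two times the distance to the zero, and it eats the target, as in maple at 0.11 M. Above it, the target left is two times that distance, until elm's roof is met, where substrate stays over and the reagent is the limiting reagent. For Saturday's that is 0.240 M, with no rate constant needed.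

Her forecast is 0.003 M, 0.235 M, 0.47 M, 0.47 M, so rises all the way, reading elm's roof a little lower than he does and setting Saturday's a little below the plain reckoning above. Its ground for that roof: “because the reagent is used up, not the substrate”.

The simulation gives 0.00284 M, 0.238 M, 0.481 M, 0.481 M, so rises all the way. Her row stands for Wednesday's and Saturday's. His view keeps Monday's and Tuesday's, which end with over-reaction product at 4.93% and 2.63% of the substrate charged.

    initiator → 2 initiating radical (k = 0.0280 /s)
    substrate + initiating radical → chain carrier (k = 32000 /M/s)
    reagent + chain carrier → target + initiating radical (k = 3.00 × 10⁵ /M/s)
    2 chain carrier → ended chains (k = 1.20 × 10⁸ /M/s)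
    reagent + target → over-reaction product (k = 0.120 /M/s)

In Wednesday's, the half-life of the target by the over-reaction step alone, the other concentrations as charged, is 0.17 min, short against the run's 3.0 min, and the flask ends with 1.42% target and 0.164 M of reagent, against 0.160 M from two times the distance of its substrate charge below the break-even charge. Two times Saturday's distance above the break-even charge is 0.240 M, and Saturday's ends with 0.102% of its reagent and 0.238 M target.

The earlier runs and the new flask were generated by integration with made-up constants; noise was put on by code.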